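Readings and results are calculated for an exercise, and the scatter is random.

A percentage times a charge is an amount. A solid substrate turns to product under free catalyst, and the question is how much free product stands in each flask.

| setting | south-east | south | north-west | maple | birch | elm | cedar |
|---|---|---|---|---|---|---|---|
| solid substrate | 25 mM | 100 mM | 420 mM | 20 mM | 60 mM | 200 mM | 500 mM |
| free catalyst | 40 µM | 40 µM | 40 µM | 40 µM | 40 µM | 40 µM | 40 µM |
| remark | run made earlier | run made earlier | run made earlier |  |  |  |  |
| time |  |  |  | 2.0 h | 2.0 h | 2.0 h | 2.0 h |

| run | time / min | product / % | solid substrate / % |
|---|---|---|---|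
| south-east | 12.0 | 5.3 | 84.6 |
| south-east | 25.0 | 12.1 | 79.3 |
| south-east | 40.0 | 18.0 | 72.6 |
| south-east | 50.0 | 23.1 | 67.7 |
| south-east | 60.0 | 26.4 | 64.9 |
| south | 12.0 | 1.7 | 97.1 |
| south | 25.0 | 2.5 | 95.5 |
| south | 40.0 | 4.3 | 93.2 |
| south | 50.0 | 7.8 | 91.8 |
| south | 60.0 | 6.8 | 91.6 |
| north-west | 5.00 | 1.9 | 98.8 |
| north-west | 15.0 | 1.0 | 98.5 |
| north-west | 30.0 | 0.5 | 97.5 |
| north-west | 40.0 | 2.2 | 99.7 |
| north-west | 60.0 | 1.4 | 98.3 |

(scatter of a reading: 1 percentage point)

- at the start none of the solid substrate is in solution
- a reading or a percentage of product counts all its forms, free or not
- the concentration of product that is asked is that of its free form alone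
- "hardly changes" means that all values lie within two and a half points (for a concentration: within two and a half percent of the largest)

- [product] (only what is free in solution) at the end for maple, birch, elm, cedar, in this order
- the course of these numbers from the first flask to the last (rises all the way / falls all the way / falls, then rises / rises, then falls / hardly changes)

At 60.0 min the south-east run holds 26.4% of 25 mM, which is 6.60 mM of product. The south run, with 4.00 times that charge, holds 6.80 mM at the same time. So I take the charge out of the pace (zero order, in the usual term) and read 0.110 mM/min of product, a reading with its scatter.

The quantity I carry is the lifetime of a charge, that charge divided by this pace: 182 min for maple. Maple has the smallest charge, and its lifetime is longer than the run of 120 min. So I expect solid to stand to the end in each of the four flasks, and the elapsed share of the lifetime gives the share of the charge turned to product. That makes my total product 13.2 mM in each flask.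

Two chemists then part over the free form. Ines counts that product as free. Tom objects that the columns count every form of product, and that 2.17 mM of the south-east charge lies in neither column at 60.0 min, so a small dissolved stock sits beside a solid. Product may behave likewise, he says, with a flat row at a ceiling that these columns do not show, below 13.2 mM.

Ines's forecast is 13.7 mM at each point, slightly above my total, and hardly changes: “All four flasks should therefore match”.

The simulation gives 0.395 mM, 0.395 mM, 0.395 mM and 0.395 mM: hardly changes.

    starting material + free catalyst ⇌ catalyst intermediate (K = 3100 /M, k = 21.0 /M/s)
    catalyst intermediate → free catalyst + product (k = 21.0 /s)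
    solid substrate ⇌ starting material, rate k3*(cs3 - [starting material]) while solid is left; crystals form when [starting material] > cs3 (solubility = 2.50 mM, k = 0.0110 /s)
    crystals ⇌ product, rate k4*(cs4 - [product]) while solid is left; crystals form when [product] > cs4 (solubility = 0.360 mM, k = 0.0560 /s)

Tom is right: at 2.00 h maple holds 69.2% of its charge as product, and 67.3% of the charge, counted within that product, stands as crystals. Ines's view has its region below the crystal limit of 0.36 mM, worth an estimated 3.27 min at the pace I read. Maple's run spends 65.9% of its lifetime, against that 69.2%. Cedar's lifetime is 75.8 h, so 20.0 h spends 26.4% of it, and at that time cedar holds 28.0% of its charge as product.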